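## Structural features

The target is an abietane-type tetracycle: a fully substituted catechol ring (ring C, C8–C9–C11–C12–C13–C14, only C14 bearing hydrogen) is fused through C8–C9 to a cyclohexane ring B, which shares the C5–C10 bond with a gem-dimethylcyclohexane ring A. A δ-lactone spans ring B from the C20 carboxyl carbon on C10 to the benzylic oxygen on C7, so that C10 and C7 are the bridgeheads of a 2-oxabicyclo[2.2.2]octanone. Three of the four stereocentres are clustered: the quaternary C10 (bearing C9, C20, C1 and C5) is bonded directly to C5, and C7 is tied to both through the bridge, whereas C15 in the 1-acetoxyprop-2-yl chain on C13 is remote and cannot be controlled from the core. Fragile elements are the air-sensitive catechol, the primary acetate (lost to base, hydride and strong nucleophiles) and the C7–O bond, which is benzylic, para to the C12 oxygen and therefore ionisable. The real difficulty is the all-carbon quaternary centre C10, wedged between an ortho-oxygenated arene, C5 and the C4 gem-dimethyl group, together with independent absolute control of C15. The key step uses the fact that C10 is the single atom closing the chain C1–C2–C3–C4–C5 into ring A: an arylacetate α-carbon that already carries C9 and C20 can be joined to C1 by SN2 displacement and to C5 by allylic substitution, leaving C6=C7 as a vinyl handle for ring B.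

## Logic of the disconnections

**31 ⇒ 30.** The two aryl O–CH3 bonds (at O11 and O12) are cut last. The free catechol is the most oxidation-prone function and should exist only in the final compound, and methyl ethers tolerate organolithium, amide base, palladium, borane and strong acid. The gain is an inert arene for every earlier step. The demand is an ether cleavage that spares the acetate and the benzylic lactone of 30.

**30 ⇒ 29 ⇒ 28.** The C7–C8 bond and the lactone C7–O bond are cut together, and the acid is returned to its tert-butyl ester. Both bonds end at one carbon of aldehyde oxidation level; C8 is the only free position ortho to C9 and is para to O12; the C20 carboxyl can reach C7 only from its own face, so C7 needs no separate control. The gain is that a tetracycle with three core stereocentres becomes one carbocycle with two. The demand is that one acid treatment unmasks the carboxyl, drives arene attack and closes the bridge, so O16 must already carry the acid-stable acetate.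

**28 ⇒ 27 ⇒ 25.** The C7 carbonyl is traced through the primary alcohol 27 to the C6=C7 vinyl group of 25 (a C7–O cut, no C–C bond). A vinyl group on C5 is exactly what allylic substitution at C5 leaves behind. The gain is a two-carbon arm without functionality during the key step. The demand is anti-Markovnikov hydration in the presence of two esters.

**25 ⇒ 24 ⇒ 23.** The O16–acetyl bond is exchanged for an O16–silyl bond. An acetate would not survive the bases of steps 11–13, and a silyl ether would not survive the acid of step 17. The gain is a single protecting group through the metalation and annulation steps. The demand is that the exchange sits directly after the key step.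

**23 ⇒ 21 + 10 (key).** The C10–C1 and C10–C5 bonds of ring A are cut. C10 of 21 is a doubly activated, twice-deprotonatable carbon, and 10 offers a primary iodide at C1 and an allyl unit at C5–C7. The gain is that ring A, the quaternary centre and both ring stereocentres arise from two fragments of similar size; (1R,2S) in 23, with the arene trans to the vinyl group, maps onto 10R,5S of 31. The demand is SN2 at C1 before ionisation at C7, closure at the hindered C5, ligand control of the allyl face and an equatorial arene in the closing chair.

**10 ⇒ 9 ⇒ 8 ⇒ 7 ⇒ 5 + 6.** Functional group changes (C1–I to C1–Cl, carbonate to alcohol, alcohol to ester) precede the cut of the C5=C6 double bond. A stabilised phosphonate delivers C6 and C7 with E geometry. The gain is a simple non-enolisable aldehyde 5. The demand is a chloride that survives phosphonate anion and hydride and is exchanged for iodide only at the end.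

**5 ⇒ 4 ⇒ 3 ⇒ 1 + 2.** The aldehyde carbon is taken back to a nitrile and the C3–C4 bond is cut. Alkylating the anion of 1 builds the quaternary C4, and a nitrile reaches the aldehyde level in one controlled reduction. The demand is displacement of bromide only in 2.

**21 ⇒ 19 + 20.** The C9–C10 (aryl–CH2) bond is cut. Catalytic enolate arylation adds C10 and C20 in one step as the tert-butyl ester needed later. The demand is monoarylation.

**19 ⇒ 18 ⇒ 17.** The C9–Br bond is returned to C9–H. The methoxy group at C11 is the only director with a free ortho position. The demand is ring lithiation without attack at the benzylic C15–H.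

**17 ⇒ 16 ⇒ 15 ⇒ 14 ⇒ 13 ⇒ 11 + 12.** The C15–CH3 bond and the N-acyl bond are cut. C15 is set by auxiliary-controlled enolate methylation of predictable sense. The gain is a return to a commercial arylacetic acid and a commercial auxiliary. The demand is diastereoselective methylation and non-epimerising reductive cleavage.

## Other disconnections considered

Alternative 1: The cut runs through C7–C8 and C7–O, so ring B and the lactone bridge are removed together and the dimethyl ether A1 is traced to the ring-A aldehyde acid A2.
- **Forward step:** acid activates the C7 aldehyde of A2, directly or through the acyloxocarbenium ion of its lactol form; C8 attacks, and the benzylic C7 centre is trapped by the C20 carboxyl to give A1.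
- **In favour:** two bonds, two rings and one stereocentre arise in one operation. C8 is the only open position ortho to C9 and lies para to O12. The C7 configuration is imposed by the bridge, and any loss of configuration at C7 or elimination towards C6 is corrected by re-ionisation to the same benzylic cation.
- **Against:** it is silent on how A2 obtains its quaternary C10 next to C5 in enantiopure form, and every other group must tolerate strong acid.
- **Comparison:** on structure it generates more complexity per step than the chosen key step and is in that respect the better transform. On mechanism it is cationic and substrate-controlled, needing no chiral catalyst, which is a further point in its favour. On step economy it neither adds nor saves steps, because it is a complement and not a rival: the chosen route uses this very closure as step 17, A2 being identical with 29 and A1 with 30. On the endgame the two plans are therefore equal, and the chosen key step supplies what this one presupposes.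

Alternative 2: Only the C16–O bond is cut back to a C16–H bond, so the target derives from carnosol A3, with C5, C7 and C10 already in place.
- **Forward step:** both phenols of A3 are first converted into the bis(diethylsilyl) ether A4. In A4 an iridium catalyst ([Ir(cod)OMe]2, a chiral N,N ligand and a sacrificial olefin as hydrogen acceptor) lets the O12-bound silicon insert into one of the two diastereotopic methyl C–H bonds, closing benzoxasiline A5. Tamao–Fleming oxidation of A5 would give triol A6, and acetylation of the primary hydroxyl of A6 the target.
- **In favour:** methyl C–H bonds are the preferred sites of this silylation, and the six-membered oxasiline is the only ring the O12 tether can form with a primary C–H bond. From A3 the sequence is about four steps, so if A3 is bought as the natural product this is clearly the better plan in step economy. It is at least the equal of the chosen plan in the security of the three core stereocentres, which are inherited.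
- **Against:** C15 must be set by catalyst control on a congested chiral substrate whose matched or mismatched response cannot be predicted. The O11 silane of A4 can reach the C1 methylene through an equally six-membered ring. The peroxide oxidation of A5 releases a free, easily oxidised catechol next to a benzylic lactone. The final acetylation of A6 must distinguish one primary hydroxyl from two phenols.
- **Comparison:** on structure, if A3 itself must be synthesised the advantage disappears, because the quaternary C10 and the lactone still have to be built. On mechanism the alternative is the more direct, since it functionalises an unactivated C–H bond, whereas the chosen plan fixes C15 at the outset with an auxiliary of known sense and carries the acetate through, which makes it the more certain. On step economy the alternative is the better from purchased A3 and no better from simple starting materials.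

Alternative 3: The cut removes ring C through C8–C14 and C9–C11, leading to the bicyclic alkenylstannane A7 (ring A, the C5–C6–C7 bridge and the lactone, with a C8=C9 double bond) and the 4-chlorocyclobutenone A8 carrying C13, C15 and the acetate.
- **Forward step:** Stille coupling (Pd2(dba)3, tri(2-furyl)phosphine) joins C8 of A7 to C14 of A8 to give the 4-alkenylcyclobutenone A9. On warming, A9 would undergo four-electron ring opening, six-electron ring closure (C9–C11) and tautomerisation to the C11 phenol A10.
- **In favour:** the penta-substituted arene is built regiospecifically without directed metalation, and here the alternative is the better of the two. C15 is made on the small fragment A8. In convergence it is the equal of the chosen plan.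
- **Against:** A10 lacks O12, so an ortho-oxygenation of a hindered phenol (oxidation to the quinone level, then reduction) is added at the very end. A7 already contains the hard part of the molecule (quaternary C10 with C20 and the C7–O bond) and needs its own enantioselective synthesis. The 2-oxabicyclo[2.2.2]octenone of A7 and A9 is the kind of ring that loses CO2 by retro-[4+2] reaction in the temperature range of the ketene cascade. Tin is used stoichiometrically.
- **Comparison:** on structure the chosen plan buys the arene with both oxygens in place and spends its key step on C10 and C5, whereas the alternative spends its key step on an arene that still needs oxidation. On mechanism the pericyclic cascade needs no control element and is the more predictable of the two key steps, but it is thermal and competes with decarboxylative fragmentation of the bridge. On step economy the alternative is expected to be longer overall, because A7 and the late oxygenation add steps that the chosen plan does not need.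

Key step: step 13

Assumption: the (R,R) antipode of the diphosphine is written in step 13; the sense of induction at C5 for this nucleophile class is taken from the usual working model of the ligand family, and the equally available (S,S) antipode would be used should the model prove inverted.

Abbreviations: ArSi = 4-[(2S)-1-{[tert-butyl(dimethyl)silyl]oxy}propan-2-yl]-2,3-dimethoxyphenyl; ArAc = 4-[(2S)-1-acetoxypropan-2-yl]-2,3-dimethoxyphenyl; TBS = tert-butyldimethylsilyl; Boc2O = di-tert-butyl dicarbonate; DMAP = 4-(dimethylamino)pyridine; TMEDA = N,N,N′,N′-tetramethylethane-1,2-diamine; 9-BBN = 9-borabicyclo[3.3.1]nonane.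

## Route

Step 1
Reactants: 1 isobutyronitrile (2-methylpropanenitrile); 2 1-bromo-3-chloropropane
Product: 3 5-chloro-2,2-dimethylpentanenitrile
Conditions: LiN(i-Pr)2, THF, −78 °C; then 2, −78 °C → rt
Reagents that add atoms: none
Why: α-Alkylation of a nitrile-stabilised carbanion; the tertiary anion of 1 displaces bromide, the better leaving group, and keeps the chloride as a latent C1 electrophile, and 3 has no α-hydrogen left for a second alkylation.

Step 2
Reactants: 3
Product: 5 5-chloro-2,2-dimethylpentanal, via N-(diisobutylalumanyl)aldimine 4 (not isolated)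
Conditions: i-Bu2AlH, CH2Cl2, −78 °C; then aq. HCl, 0 °C
Reagents that add atoms: water, O
Why: Partial reduction of a nitrile; one hydride addition gives the aluminium aldimine 4, which is not reduced further at low temperature and is hydrolysed to the aldehyde on work-up, and 5 is non-enolisable.

Step 3
Reactants: 5; 6 triethyl phosphonoacetate
Product: 7 ethyl (E)-7-chloro-4,4-dimethylhept-2-enoate
Conditions: NaH, THF, 0 °C → rt
Reagents that add atoms: none
Why: Horner–Wadsworth–Emmons olefination; stabilised phosphonate anions give (E)-enoates, the more so with an α-quaternary aldehyde, and the primary chloride is inert to the phosphonate anion at this temperature.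

Step 4
Reactants: 7
Product: 8 (E)-7-chloro-4,4-dimethylhept-2-en-1-ol
Conditions: i-Bu2AlH (2.2 equiv), CH2Cl2, −78 → 0 °C; aq. KNaC4H4O6
Reagents that add atoms: none
Why: 1,2-Reduction of an enoate by an electrophilic aluminium hydride gives the allylic alcohol without conjugate reduction; alkene geometry and chloride are untouched.

Step 5
Reactants: 8
Product: 9 tert-butyl (E)-7-chloro-4,4-dimethylhept-2-en-1-yl carbonate
Conditions: Boc2O, DMAP (cat.), CH2Cl2, 0 °C → rt
Reagents that add atoms: di-tert-butyl dicarbonate, CC(C)(C)OC(=O)OC(=O)OC(C)(C)C
Why: DMAP-catalysed O-acylation of a primary allylic alcohol; the tert-butyl carbonate is chosen because its ionisation by palladium releases CO2 and tert-butoxide, the base needed in step 13.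

Step 6
Reactants: 9
Product: 10 tert-butyl (E)-7-iodo-4,4-dimethylhept-2-en-1-yl carbonate
Conditions: NaI, acetone, reflux
Reagents that add atoms: sodium iodide, [Na+].[I-]
Why: Finkelstein halide exchange driven by precipitation of NaCl; the allylic carbonate is a poor leaving group towards iodide under neutral conditions, and the iodide is made last because it is the least storable function.

Step 7
Reactants: 11 (2,3-dimethoxyphenyl)acetic acid; 12 (S)-4-benzyloxazolidin-2-one
Product: 14 (S)-4-benzyl-3-[(2,3-dimethoxyphenyl)acetyl]oxazolidin-2-one, via mixed pivalic anhydride 13 (not isolated)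
Conditions: t-BuCOCl, Et3N, THF, −20 °C; then 12, LiCl, −20 °C → rt
Reagents that add atoms: none
Why: N-Acylation of the auxiliary through a mixed anhydride; the hindered pivaloyl carbonyl of 13 is not attacked, so the LiCl-activated oxazolidinone is acylated at the arylacetyl carbon, and no stereocentre is formed.

Step 8
Reactants: 14
Product: 15 (S)-4-benzyl-3-[(2S)-2-(2,3-dimethoxyphenyl)propanoyl]oxazolidin-2-one
Conditions: NaN(SiMe3)2, THF, −78 °C; then MeI, −78 °C
Reagents that add atoms: iodomethane, CI
Why: Evans alkylation; the chelated (Z)-sodium enolate is methylated on the face opposite the benzyl group, which sets C15 as (S) (the arene outranks methyl, so the usual sense of attack reads S here), and the minor diastereomer is removed by chromatography or crystallisation.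

Step 9
Reactants: 15
Product: 16 (2S)-2-(2,3-dimethoxyphenyl)propan-1-ol
Conditions: LiBH4, MeOH (1 equiv), Et2O, 0 °C
Reagents that add atoms: none
Why: Reductive cleavage of the auxiliary; hydride attacks the exocyclic imide carbonyl and releases 12 for reuse, and the medium is not basic enough to enolise the α-aryl centre, so C15 keeps its configuration.

Step 10
Reactants: 16
Product: 17 tert-butyl{[(2S)-2-(2,3-dimethoxyphenyl)propyl]oxy}dimethylsilane
Conditions: TBSCl, imidazole, CH2Cl2, rt
Reagents that add atoms: tert-butyl(chloro)dimethylsilane, CC(C)(C)[Si](C)(C)Cl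
Why: Standard silylation of a primary alcohol; the silyl ether tolerates the organolithium, amide bases and palladium of steps 11–13 and is a poor director of metalation.

Step 11
Reactants: 17
Product: 19 {[(2S)-2-(4-bromo-2,3-dimethoxyphenyl)propyl]oxy}(tert-butyl)dimethylsilane, via aryllithium 18 (not isolated)
Conditions: n-BuLi, TMEDA, Et2O, 0 °C → rt; then BrCCl2CCl2Br, −78 °C → rt
Reagents that add atoms: 1,2-dibromo-1,1,2,2-tetrachloroethane, ClC(Cl)(Br)C(Cl)(Cl)Br
Why: Directed ortho-metalation; the methoxy group beside the free ring position is the only director with an ortho hydrogen, so lithiation occurs at the future C9, while the tertiary benzylic C15–H is kinetically far less acidic; bromine is then transferred from the perhaloethane with loss of tetrachloroethene.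

Step 12
Reactants: 19; 20 tert-butyl acetate
Product: 21 tert-butyl 2-{4-[(2S)-1-{[tert-butyl(dimethyl)silyl]oxy}propan-2-yl]-2,3-dimethoxyphenyl}acetate
Conditions: LiN(SiMe3)2 (2.3 equiv), Pd(dba)2 (2 mol %), P(t-Bu)3 (2 mol %), toluene, rt
Reagents that add atoms: none
Why: Palladium-catalysed α-arylation of an ester enolate; oxidative addition of 19 to the zerovalent palladium–phosphine complex, transmetalation with the lithium enolate of 20 and reductive elimination form the aryl–CH2 bond. Excess base holds the more acidic product as its enolate and suppresses diarylation, and the tert-butyl ester resists Claisen condensation.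

Step 13
Reactants: 21; 10
Product: 23 tert-butyl (1R,2S)-1-(ArSi)-2-ethenyl-3,3-dimethylcyclohexane-1-carboxylate, via open-chain alkylation product 22 (not isolated)
Conditions: LiN(SiMe3)2 (1.05 equiv), THF, −78 °C, then 10, −78 → 0 °C; then Pd2(dba)3·CHCl3 (2.5 mol %), (R,R)-N,N′-(cyclohexane-1,2-diyl)bis[2-(diphenylphosphanyl)benzamide] (7.5 mol %), 0 °C → rt
Reagents that add atoms: none
Why: LiN(SiMe3)2 converts 21 into its lithium enolate, which displaces iodide from 10 by SN2 to give 22 (C10–C1); no palladium is present at this stage, so the allylic carbonate is untouched. The zerovalent palladium–diphosphine complex then ionises the carbonate of 22 with loss of CO2, and the tert-butoxide set free regenerates the tertiary ester enolate at C10, which attacks the π-allyl unit on the face opposite the metal. The closest known reaction type is the intramolecular Tsuji–Trost asymmetric allylic alkylation of stabilised carbon nucleophiles that forms vinyl-substituted six-membered carbocycles, here preceded by an enolate alkylation to make a [5+1] annulation. Ring A closes in the 6-exo mode by attack at the internal terminus C5; attack at C7 would require an eight-membered ring, and the quaternary C4 excludes β-hydride elimination from the allyl complex. C5 is controlled by the chiral ligand: the two diastereomeric π-allyl complexes interconvert through the η1 form at the unsubstituted C7 terminus (helped by the iodide present), and the ligand pocket lets one of them cyclise faster. C10 is controlled by the chair-like transition state, in which the arene takes the equatorial and the enolate carbon C20 the axial position so that the arene avoids the axial C4 methyl group, which places the arene trans to the vinyl group. The step needs reaction at C1 before C5 (secured by adding the catalyst only after the alkylation), internal regioselectivity (secured by ring size) and freedom from ester self-condensation (secured by the tert-butyl ester).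

Step 14
Reactants: 23
Product: 25 tert-butyl (1R,2S)-1-(ArAc)-2-ethenyl-3,3-dimethylcyclohexane-1-carboxylate, via primary alcohol 24 (not isolated)
Conditions: Bu4NF, THF, 0 °C → rt; then Ac2O, Et3N, DMAP (cat.), rt
Reagents that add atoms: acetic anhydride, CC(=O)OC(C)=O
Why: Fluoride desilylation followed by acetylation in the same flask; the exchange is made here because the acetate, unlike the silyl ether, survives the strong acid of step 17 and is the ester required in 31, while it could not have survived the bases of steps 11–13.

Step 15
Reactants: 25
Product: 27 tert-butyl (1R,2S)-1-(ArAc)-2-(2-hydroxyethyl)-3,3-dimethylcyclohexane-1-carboxylate, via B-alkyl-9-BBN adduct 26 (not isolated)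
Conditions: 9-BBN, THF, rt → 60 °C; then NaBO3·4H2O, H2O, rt
Reagents that add atoms: sodium perborate, [Na+].[O-]OB=O
Why: Anti-Markovnikov hydroboration of a monosubstituted alkene with a dialkylborane that does not reduce esters, followed by perborate oxidation, which is mild enough for the acetate; boron adds to the terminal carbon C7, so no stereocentre is formed.

Step 16
Reactants: 27
Product: 28 tert-butyl (1R,2S)-1-(ArAc)-3,3-dimethyl-2-(2-oxoethyl)cyclohexane-1-carboxylate
Conditions: Dess–Martin periodinane, CH2Cl2, 0 °C → rt
Reagents that add atoms: none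
Why: Dess–Martin oxidation of a primary alcohol to the aldehyde under near-neutral conditions; the α-carbon C6 is a methylene, so there is nothing to epimerise.

Step 17
Reactants: 28
Product: 30 (5S,7S,10R,15S)-16-acetoxy-11,12-dimethoxyabieta-8,11,13-trien-20,7-olide, via aldehyde acid 29 (not isolated)
Conditions: CF3CO2H, CH2Cl2, 0 °C → rt; then CF3SO3H (cat.), 0 °C
Reagents that add atoms: none
Why: Acidolysis of the tert-butyl ester gives 29, whose aldehyde (free or as the lactol with the C20 acid) is activated by the stronger acid and attacked by C8, the only free position ortho to C9 and para to the C12 methoxy group (intramolecular Friedel–Crafts hydroxyalkylation closing six-membered ring B); the benzylic C7 centre is then captured by the C20 acid. The carboxyl can bridge only from the face of ring B on which it sits, so C7 can form only as (S), and the epimeric alcohol or the C6=C7 styrene would funnel to the same lactone through the benzylic cation.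

Step 18
Reactants: 30
Product: 31 (5S,7S,10R,15S)-16-acetoxy-11,12-dihydroxyabieta-8,11,13-trien-20,7-olide [(15S)-16-acetoxycarnosol]
Conditions: BBr3, CH2Cl2, −78 → −10 °C; aq. NaHCO3
Reagents that add atoms: none
Why: Lewis-acid cleavage of aryl methyl ethers through the cyclic catechol borate, hydrolysed on work-up; at low temperature an alkyl acetate and the lactone carbonyl are much less reactive than the aryl ethers, and a C7–O bond that ionises can only re-close to the same bridged lactone, so no stereocentre is affected.

## Compound list

1 | isobutyronitrile (2-methylpropanenitrile) | CC(C)C#N | starting material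
2 | 1-bromo-3-chloropropane | ClCCCBr | starting material
3 | 5-chloro-2,2-dimethylpentanenitrile | N#CC(C)(C)CCCCl | intermediate
4 | N-(diisobutylalumanyl)-5-chloro-2,2-dimethylpentan-1-imine | ClCCCC(C)(C)C=N[Al](CC(C)C)CC(C)C | intermediate
5 | 5-chloro-2,2-dimethylpentanal | O=CC(C)(C)CCCCl | intermediate
6 | triethyl phosphonoacetate | CCOC(=O)CP(=O)(OCC)OCC | starting material
7 | ethyl (E)-7-chloro-4,4-dimethylhept-2-enoate | CCOC(=O)/C=C/C(C)(C)CCCCl | intermediate
8 | (E)-7-chloro-4,4-dimethylhept-2-en-1-ol | OC/C=C/C(C)(C)CCCCl | intermediate
9 | tert-butyl (E)-7-chloro-4,4-dimethylhept-2-en-1-yl carbonate | CC(C)(C)OC(=O)OC/C=C/C(C)(C)CCCCl | intermediate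
10 | tert-butyl (E)-7-iodo-4,4-dimethylhept-2-en-1-yl carbonate | CC(C)(C)OC(=O)OC/C=C/C(C)(C)CCCI | intermediate
11 | (2,3-dimethoxyphenyl)acetic acid | COc1cccc(CC(=O)O)c1OC | starting material
12 | (S)-4-benzyloxazolidin-2-one | O=C1N[C@@H](Cc2ccccc2)CO1 | starting material
13 | (2,3-dimethoxyphenyl)acetic pivalic anhydride | COc1cccc(CC(=O)OC(=O)C(C)(C)C)c1OC | intermediate
14 | (S)-4-benzyl-3-[(2,3-dimethoxyphenyl)acetyl]oxazolidin-2-one | COc1cccc(CC(=O)N2[C@@H](Cc3ccccc3)COC2=O)c1OC | intermediate
15 | (S)-4-benzyl-3-[(2S)-2-(2,3-dimethoxyphenyl)propanoyl]oxazolidin-2-one | COc1cccc([C@H](C)C(=O)N2[C@@H](Cc3ccccc3)COC2=O)c1OC | intermediate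
16 | (2S)-2-(2,3-dimethoxyphenyl)propan-1-ol | OC[C@@H](C)c1cccc(OC)c1OC | intermediate
17 | tert-butyl{[(2S)-2-(2,3-dimethoxyphenyl)propyl]oxy}dimethylsilane | CC(C)(C)[Si](C)(C)OC[C@@H](C)c1cccc(OC)c1OC | intermediate
18 | {4-[(2S)-1-{[tert-butyl(dimethyl)silyl]oxy}propan-2-yl]-2,3-dimethoxyphenyl}lithium | CC(C)(C)[Si](C)(C)OC[C@@H](C)c1ccc([Li])c(OC)c1OC | intermediate
19 | {[(2S)-2-(4-bromo-2,3-dimethoxyphenyl)propyl]oxy}(tert-butyl)dimethylsilane | CC(C)(C)[Si](C)(C)OC[C@@H](C)c1ccc(Br)c(OC)c1OC | intermediate
20 | tert-butyl acetate | CC(=O)OC(C)(C)C | starting material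
21 | tert-butyl 2-{4-[(2S)-1-{[tert-butyl(dimethyl)silyl]oxy}propan-2-yl]-2,3-dimethoxyphenyl}acetate | CC(C)(C)[Si](C)(C)OC[C@@H](C)c1ccc(CC(=O)OC(C)(C)C)c(OC)c1OC | intermediate
22 | tert-butyl (7E)-9-[(tert-butoxycarbonyl)oxy]-2-{4-[(2S)-1-{[tert-butyl(dimethyl)silyl]oxy}propan-2-yl]-2,3-dimethoxyphenyl}-6,6-dimethylnon-7-enoate (both C2 epimers) | CC(C)(C)[Si](C)(C)OC[C@@H](C)c1ccc(C(CCCC(C)(C)/C=C/COC(=O)OC(C)(C)C)C(=O)OC(C)(C)C)c(OC)c1OC | intermediate
23 | tert-butyl (1R,2S)-1-{4-[(2S)-1-{[tert-butyl(dimethyl)silyl]oxy}propan-2-yl]-2,3-dimethoxyphenyl}-2-ethenyl-3,3-dimethylcyclohexane-1-carboxylate | CC(C)(C)[Si](C)(C)OC[C@@H](C)c1ccc(c(OC)c1OC)[C@@]1(C(=O)OC(C)(C)C)CCCC(C)(C)[C@@H]1C=C | intermediate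
24 | tert-butyl (1R,2S)-2-ethenyl-1-{4-[(2S)-1-hydroxypropan-2-yl]-2,3-dimethoxyphenyl}-3,3-dimethylcyclohexane-1-carboxylate | OC[C@@H](C)c1ccc(c(OC)c1OC)[C@@]1(C(=O)OC(C)(C)C)CCCC(C)(C)[C@@H]1C=C | intermediate
25 | tert-butyl (1R,2S)-1-{4-[(2S)-1-acetoxypropan-2-yl]-2,3-dimethoxyphenyl}-2-ethenyl-3,3-dimethylcyclohexane-1-carboxylate | CC(=O)OC[C@@H](C)c1ccc(c(OC)c1OC)[C@@]1(C(=O)OC(C)(C)C)CCCC(C)(C)[C@@H]1C=C | intermediate
26 | tert-butyl (1R,2S)-1-{4-[(2S)-1-acetoxypropan-2-yl]-2,3-dimethoxyphenyl}-2-[2-(9-borabicyclo[3.3.1]nonan-9-yl)ethyl]-3,3-dimethylcyclohexane-1-carboxylate | CC(=O)OC[C@@H](C)c1ccc(c(OC)c1OC)[C@@]1(C(=O)OC(C)(C)C)CCCC(C)(C)[C@@H]1CCB1C2CCCC1CCC2 | intermediate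
27 | tert-butyl (1R,2S)-1-{4-[(2S)-1-acetoxypropan-2-yl]-2,3-dimethoxyphenyl}-2-(2-hydroxyethyl)-3,3-dimethylcyclohexane-1-carboxylate | CC(=O)OC[C@@H](C)c1ccc(c(OC)c1OC)[C@@]1(C(=O)OC(C)(C)C)CCCC(C)(C)[C@@H]1CCO | intermediate
28 | tert-butyl (1R,2S)-1-{4-[(2S)-1-acetoxypropan-2-yl]-2,3-dimethoxyphenyl}-3,3-dimethyl-2-(2-oxoethyl)cyclohexane-1-carboxylate | CC(=O)OC[C@@H](C)c1ccc(c(OC)c1OC)[C@@]1(C(=O)OC(C)(C)C)CCCC(C)(C)[C@@H]1CC=O | intermediate
29 | (1R,2S)-1-{4-[(2S)-1-acetoxypropan-2-yl]-2,3-dimethoxyphenyl}-3,3-dimethyl-2-(2-oxoethyl)cyclohexane-1-carboxylic acid | CC(=O)OC[C@@H](C)c1ccc(c(OC)c1OC)[C@@]1(C(=O)O)CCCC(C)(C)[C@@H]1CC=O | intermediate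
30 | (5S,7S,10R,15S)-16-acetoxy-11,12-dimethoxyabieta-8,11,13-trien-20,7-olide | CC(=O)OC[C@@H](C)c1cc2c(c(OC)c1OC)[C@@]13CCCC(C)(C)[C@@H]1C[C@@H]2OC3=O | intermediate
31 | (5S,7S,10R,15S)-16-acetoxy-11,12-dihydroxyabieta-8,11,13-trien-20,7-olide [(15S)-16-acetoxycarnosol] | CC(=O)OC[C@@H](C)c1cc2c(c(O)c1O)[C@@]13CCCC(C)(C)[C@@H]1C[C@@H]2OC3=O | target

## Step count and least certain steps

Total: 18 steps. Longest linear sequence: 12 steps (steps 1–6 or steps 7–12, followed by steps 13–18).

**Step 13 (key step).** The ring closure has to occur at a neopentyl allyl terminus inside a bulky ligand pocket and form a quaternary centre. It may therefore be outrun by intermolecular attack of an enolate or of tert-butoxide at the open C7 terminus, leading to oligomerisation or allyl ether formation. Facial selection may erode if cyclisation is not slower than the allyl-face exchange, and the closing chair may place the arene cis to the vinyl group.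
Fallback, from 21 and 7, returning at 28: the allyl electrophile is replaced by a Michael acceptor. Chloride 7 is converted with NaI in acetone into ethyl (E)-7-iodo-4,4-dimethylhept-2-enoate F1. The lithium enolate of 21 (LiN(SiMe3)2, THF, −78 °C) is alkylated with F1 at C1 to give the open-chain diester 9-tert-butyl 1-ethyl (2E)-8-(ArSi)-4,4-dimethylnon-2-enedioate F2; the β-carbon C5 of F1 is shielded by C4 against intermolecular conjugate addition, and there is no γ-hydrogen. Catalytic KOt-Bu in t-BuOH/THF then closes ring A by reversible 6-exo-trig conjugate addition of the C10 enolate to C5, which should settle on the isomer with the arene trans to the acetate arm, tert-butyl (1R,2S)-1-(ArSi)-2-(2-ethoxy-2-oxoethyl)-3,3-dimethylcyclohexane-1-carboxylate F3. No chiral catalyst is involved, so F3 would be accompanied by its (1S,2R) diastereomer F4; because of C15 the two are diastereomers and would be separated by chromatography, at the cost of half the material. i-Bu2AlH at −78 °C reduces only the unhindered ethyl ester of F3 to the aldehyde, tert-butyl (1R,2S)-1-(ArSi)-3,3-dimethyl-2-(2-oxoethyl)cyclohexane-1-carboxylate F5. HF·pyridine in THF removes the silyl group to give tert-butyl (1R,2S)-1-{4-[(2S)-1-hydroxypropan-2-yl]-2,3-dimethoxyphenyl}-3,3-dimethyl-2-(2-oxoethyl)cyclohexane-1-carboxylate F6, and Ac2O/pyridine acetylates F6 to reach 28. Steps 14–16 are bypassed.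

**Step 17.** Arene attack at C8 may be slow because the C12 methoxy group is twisted out of conjugation by its two neighbours. Intermolecular aldol condensation of the enolisable aldehyde, or tert-butylation of the arene by the cation released from the ester, could then compete.
Fallback, from 28, returning at 30: ring B is closed by acylation instead of hydroxyalkylation. Pinnick oxidation (NaClO2, NaH2PO4, 2-methylbut-2-ene) gives the C7 acid, 2-[(1S,2R)-2-(ArAc)-2-(tert-butoxycarbonyl)-6,6-dimethylcyclohexyl]acetic acid F7. (CF3CO)2O/CF3CO2H effects intramolecular Friedel–Crafts acylation at C8 (a 4-arylbutanoic acid to 1-tetralone closure) with loss of the tert-butyl group, giving (5S,10R,15S)-16-acetoxy-11,12-dimethoxy-7-oxoabieta-8,11,13-trien-20-oic acid F8. NaBH4 in EtOH at 0 °C reduces the aryl ketone to (5S,10R,15S)-16-acetoxy-7-hydroxy-11,12-dimethoxyabieta-8,11,13-trien-20-oic acid F9, as either C7 epimer. Catalytic p-toluenesulfonic acid in toluene converts both epimers through the benzylic cation into 30.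

**Step 18.** The primary acetate may be lost by Lewis-acid acyl transfer or on work-up. The C7–O bond may ionise to a benzylic bromide that does not fully re-close, and the hindered C11 ether may cleave incompletely at the temperature the acetate tolerates.
Fallback, from 30, returning at 31: selectivity is moved from the deprotection to the acylation. K2CO3 in MeOH at 0 °C removes the primary acetate while the catechol is still protected, giving (5S,7S,10R,15S)-16-hydroxy-11,12-dimethoxyabieta-8,11,13-trien-20,7-olide F10; the lactone carbonyl sits on the quaternary C10 and should transesterify far more slowly than a primary acetate. Excess BBr3 in CH2Cl2 (−78 °C → rt) can now be used without restraint and, after aqueous work-up, gives (5S,7S,10R,15S)-11,12,16-trihydroxyabieta-8,11,13-trien-20,7-olide F11. Candida antarctica lipase B with vinyl acetate in t-BuOMe then acetylates only the primary aliphatic hydroxyl, phenols being poor acyl acceptors for the enzyme, to give 31.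

**Step 12.** Oxidative addition at the electron-rich, ortho-substituted bromide may be slow, allowing self-condensation of the acetate enolate or a second arylation of the product enolate.
Fallback, from 17 (through 18, made as in step 11), returning at 21: the two-carbon unit is added as an electrophile. Aryllithium 18 opens oxirane (Et2O, −78 °C → rt) to give 2-(ArSi)ethan-1-ol F12. 2,2,6,6-Tetramethylpiperidin-1-oxyl with PhI(OAc)2 in MeCN/H2O oxidises F12 to 2-(ArSi)acetic acid F13. Boc2O, DMAP and t-BuOH convert F13 into 21.

**Step 15.** Hydroboration of a vinyl group flanked by two quaternary carbons may need prolonged heating, during which slow ester reduction, or acetate hydrolysis in the oxidative work-up, could intervene.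
Fallback, from 25, returning at 28: nitrite-modified palladium-catalysed aerobic oxidation of the terminal olefin (PdCl2(PhCN)2, CuCl2·2H2O, AgNO2, t-BuOH/MeNO2, O2), which is aldehyde-selective, would give 28 directly and bypass 27 and step 16.

## Further compounds

F1 | step 13 | ethyl (E)-7-iodo-4,4-dimethylhept-2-enoate | CCOC(=O)/C=C/C(C)(C)CCCI
F2 | step 13 | 9-tert-butyl 1-ethyl (2E)-8-{4-[(2S)-1-{[tert-butyl(dimethyl)silyl]oxy}propan-2-yl]-2,3-dimethoxyphenyl}-4,4-dimethylnon-2-enedioate (both C8 epimers) | CC(C)(C)[Si](C)(C)OC[C@@H](C)c1ccc(C(CCCC(C)(C)/C=C/C(=O)OCC)C(=O)OC(C)(C)C)c(OC)c1OC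
F3 | step 13 | tert-butyl (1R,2S)-1-{4-[(2S)-1-{[tert-butyl(dimethyl)silyl]oxy}propan-2-yl]-2,3-dimethoxyphenyl}-2-(2-ethoxy-2-oxoethyl)-3,3-dimethylcyclohexane-1-carboxylate | CC(C)(C)[Si](C)(C)OC[C@@H](C)c1ccc(c(OC)c1OC)[C@@]1(C(=O)OC(C)(C)C)CCCC(C)(C)[C@@H]1CC(=O)OCC
F4 | step 13 | tert-butyl (1S,2R)-1-{4-[(2S)-1-{[tert-butyl(dimethyl)silyl]oxy}propan-2-yl]-2,3-dimethoxyphenyl}-2-(2-ethoxy-2-oxoethyl)-3,3-dimethylcyclohexane-1-carboxylate | CC(C)(C)[Si](C)(C)OC[C@@H](C)c1ccc(c(OC)c1OC)[C@]1(C(=O)OC(C)(C)C)CCCC(C)(C)[C@H]1CC(=O)OCC
F5 | step 13 | tert-butyl (1R,2S)-1-{4-[(2S)-1-{[tert-butyl(dimethyl)silyl]oxy}propan-2-yl]-2,3-dimethoxyphenyl}-3,3-dimethyl-2-(2-oxoethyl)cyclohexane-1-carboxylate | CC(C)(C)[Si](C)(C)OC[C@@H](C)c1ccc(c(OC)c1OC)[C@@]1(C(=O)OC(C)(C)C)CCCC(C)(C)[C@@H]1CC=O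
F6 | step 13 | tert-butyl (1R,2S)-1-{4-[(2S)-1-hydroxypropan-2-yl]-2,3-dimethoxyphenyl}-3,3-dimethyl-2-(2-oxoethyl)cyclohexane-1-carboxylate | OC[C@@H](C)c1ccc(c(OC)c1OC)[C@@]1(C(=O)OC(C)(C)C)CCCC(C)(C)[C@@H]1CC=O
F7 | step 17 | 2-[(1S,2R)-2-{4-[(2S)-1-acetoxypropan-2-yl]-2,3-dimethoxyphenyl}-2-(tert-butoxycarbonyl)-6,6-dimethylcyclohexyl]acetic acid | CC(=O)OC[C@@H](C)c1ccc(c(OC)c1OC)[C@@]1(C(=O)OC(C)(C)C)CCCC(C)(C)[C@@H]1CC(=O)O
F8 | step 17 | (5S,10R,15S)-16-acetoxy-11,12-dimethoxy-7-oxoabieta-8,11,13-trien-20-oic acid | CC(=O)OC[C@@H](C)c1cc2c(c(OC)c1OC)[C@@]1(C(=O)O)CCCC(C)(C)[C@@H]1CC2=O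
F9 | step 17 | (5S,10R,15S)-16-acetoxy-7-hydroxy-11,12-dimethoxyabieta-8,11,13-trien-20-oic acid (C7 epimers) | CC(=O)OC[C@@H](C)c1cc2c(c(OC)c1OC)[C@@]1(C(=O)O)CCCC(C)(C)[C@@H]1CC2O
F10 | step 18 | (5S,7S,10R,15S)-16-hydroxy-11,12-dimethoxyabieta-8,11,13-trien-20,7-olide | OC[C@@H](C)c1cc2c(c(OC)c1OC)[C@@]13CCCC(C)(C)[C@@H]1C[C@@H]2OC3=O
F11 | step 18 | (5S,7S,10R,15S)-11,12,16-trihydroxyabieta-8,11,13-trien-20,7-olide | OC[C@@H](C)c1cc2c(c(O)c1O)[C@@]13CCCC(C)(C)[C@@H]1C[C@@H]2OC3=O
F12 | step 12 | 2-{4-[(2S)-1-{[tert-butyl(dimethyl)silyl]oxy}propan-2-yl]-2,3-dimethoxyphenyl}ethan-1-ol | CC(C)(C)[Si](C)(C)OC[C@@H](C)c1ccc(CCO)c(OC)c1OC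
F13 | step 12 | 2-{4-[(2S)-1-{[tert-butyl(dimethyl)silyl]oxy}propan-2-yl]-2,3-dimethoxyphenyl}acetic acid | CC(C)(C)[Si](C)(C)OC[C@@H](C)c1ccc(CC(=O)O)c(OC)c1OC
F0 | step 15 | none | none
A1 | alternative 1 | (5S,7S,10R,15S)-16-acetoxy-11,12-dimethoxyabieta-8,11,13-trien-20,7-olide (identical with 30) | CC(=O)OC[C@@H](C)c1cc2c(c(OC)c1OC)[C@@]13CCCC(C)(C)[C@@H]1C[C@@H]2OC3=O
A2 | alternative 1 | (1R,2S)-1-{4-[(2S)-1-acetoxypropan-2-yl]-2,3-dimethoxyphenyl}-3,3-dimethyl-2-(2-oxoethyl)cyclohexane-1-carboxylic acid (identical with 29) | CC(=O)OC[C@@H](C)c1ccc(c(OC)c1OC)[C@@]1(C(=O)O)CCCC(C)(C)[C@@H]1CC=O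
A3 | alternative 2 | carnosol | CC(C)c1cc2c(c(O)c1O)[C@@]13CCCC(C)(C)[C@@H]1C[C@@H]2OC3=O
A4 | alternative 2 | 11,12-bis-O-(diethylsilyl)carnosol | CC[SiH](CC)Oc1c(C(C)C)cc2c(c1O[SiH](CC)CC)[C@@]13CCCC(C)(C)[C@@H]1C[C@@H]2OC3=O
A5 | alternative 2 | C16-silylated benzoxasiline of carnosol (11-O-diethylsilyl) | C[C@@H]1C[Si](CC)(CC)Oc2c1cc3c(c2O[SiH](CC)CC)[C@@]45CCCC(C)(C)[C@@H]4C[C@@H]3OC5=O
A6 | alternative 2 | (15S)-16-hydroxycarnosol | OC[C@@H](C)c1cc2c(c(O)c1O)[C@@]13CCCC(C)(C)[C@@H]1C[C@@H]2OC3=O
A7 | alternative 3 | C8 tributylstannyl alkene of the ring-A-fused 2-oxabicyclo[2.2.2]oct-5-en-3-one (C8=C9) | CCCC[Sn](CCCC)(CCCC)C2=C[C@@]13CCCC(C)(C)[C@@H]1C[C@@H]2OC3=O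
A8 | alternative 3 | (2S)-2-(4-chloro-3-oxocyclobut-1-en-1-yl)propyl acetate | CC(=O)OC[C@@H](C)C1=CC(=O)C1Cl
A9 | alternative 3 | 4-alkenylcyclobutenone from coupling of A7 with A8 | CC(=O)OC[C@@H](C)C1=CC(=O)C1C2=C[C@@]34CCCC(C)(C)[C@@H]3C[C@@H]2OC4=O
A10 | alternative 3 | 12-deoxy analogue of the target (C11 phenol) | CC(=O)OC[C@@H](C)c1cc2c(c(O)c1)[C@@]13CCCC(C)(C)[C@@H]1C[C@@H]2OC3=O
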